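The six-membered carbocycle C1–C6 (carotenoid numbering; C1 is CMe2, C3 the carbinol, C5 the oxygen-bearing quaternary carbon) is closed between C2 and C3: a neopentyl iodide at C2 adds, as an alkylchromium, to an aldehyde at C3. The step exploits the gem-dimethyl carbon C1 next to C2 (no elimination; its axial methyl forces the new C3 oxygen equatorial) and a temporary methyl-bearing stereocentre at C5, which passes its configuration to C3 and is then erased in the C5=C6 enol triflate. The precursor is an acyclic iodo keto aldehyde from asymmetric crotylboration. Sharpless epoxidation then sets C5/C6, a copper-catalysed vinyl oxirane ring expansion closes the dihydrofuran (O–C5–C6=C7–C8) and sets C8, and a Wittig reaction adds the polyene.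

Key step: step 6

Remark: the copper-catalysed ring expansion of step 13 is assumed to keep the E geometry of C7=C8 while the oxygen shifts from C6 to C8; with the oxygen held on one face by C5 this fixes C8 as R.

Step 1
Reactants: 1 isobutyronitrile
Product: 2 3-iodo-2,2-dimethylpropanenitrile
Conditions: LDA, THF, −78 °C; then CH2I2 (3 equiv), −78 °C to rt
Reagents that add atoms: diiodomethane, ICI
Why: The lithiated nitrile is alkylated by diiodomethane (nitrile-anion SN2 alkylation), and the neopentyl iodide formed has no beta hydrogen and is inert to further substitution.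

Step 2
Reactants: 2 3-iodo-2,2-dimethylpropanenitrile
Product: 4 3-iodo-2,2-dimethylpropanal, via aldimine 3 (not isolated)
Conditions: DIBAL-H (i-Bu2AlH), toluene, −78 °C; then 1 M aq. tartaric acid, 0 °C
Reagents that add atoms: water, O
Why: DIBAL adds once to the nitrile and the aluminium iminate is hydrolysed to the non-enolisable aldehyde (DIBAL nitrile reduction), leaving the neopentyl iodide untouched.

Step 3
Reactants: 4 3-iodo-2,2-dimethylpropanal
Product: 6 (3S,4S)-1-iodo-2,2,4-trimethylhex-5-en-3-ol, via borinate ester 5 (not isolated)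
Conditions: trans-but-2-ene, KOt-Bu, n-BuLi, THF, −78 to −45 °C; (−)-Ipc2BOMe [from (+)-α-pinene], −78 °C; BF3·OEt2; then 4, −78 °C; NaBO3·4H2O, H2O, rt
Reagents that add atoms: (E)-crotyldiisopinocampheylborane, C/C=C/CB([C@@H]1C[C@@H]2C[C@H]([C@H]1C)C2(C)C)[C@@H]1C[C@@H]2C[C@H]([C@H]1C)C2(C)C
Why: Brown crotylboration through a Zimmerman–Traxler chair: the (E)-crotyl group gives the anti adduct and the reagent from (+)-α-pinene attacks the Si face of the aldehyde, which sets the methyl-bearing carbon (later C5) as S and the carbinol carbon as S.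

Step 4
Reactants: 6 (3S,4S)-1-iodo-2,2,4-trimethylhex-5-en-3-ol
Product: 8 (3S,4S)-6-iodo-3,5,5-trimethylhexane-1,4-diol, via alkylborane 7 (not isolated)
Conditions: 9-BBN-H (2.5 equiv), THF, 0 °C to rt; then 30% H2O2, aq. NaOAc, 0 °C to rt
Reagents that add atoms: 9-borabicyclo[3.3.1]nonane, B1C2CCCC1CCC2 (its boron stays only in 7); hydrogen peroxide, OO
Why: Anti-Markovnikov hydroboration of the terminal vinyl group and oxidation with retention give the primary alcohol, and the nearly neutral oxidation avoids closure of the 3-iodo alkoxide to an oxetane.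

Step 5
Reactants: 8 (3S,4S)-6-iodo-3,5,5-trimethylhexane-1,4-diol
Product: 9 (3S)-6-iodo-3,5,5-trimethyl-4-oxohexanal
Conditions: (COCl)2, DMSO, CH2Cl2, −78 °C; then i-Pr2NEt, −78 to −30 °C
Reagents that add atoms: none
Why: In the Swern oxidation both hydroxyls become alkoxysulfonium ions before base is added, so the 1,4-diol goes to the keto aldehyde without lactol or lactone formation, and the hindered base at low temperature preserves the stereocentre alpha to the new ketone.

Step 6
Reactants: 9 (3S)-6-iodo-3,5,5-trimethyl-4-oxohexanal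
Product: 10 (4R,6S)-4-hydroxy-2,2,6-trimethylcyclohexan-1-one
Conditions: CrCl2 (4 equiv), CoPc (cobalt phthalocyanine, C32H16CoN8, 10 mol%), DMF, 0.01 M, rt; aqueous work-up
Reagents that add atoms: none
Why: Monovalent cobalt, formed from CoPc and CrCl2, turns the neopentyl iodide into a primary radical that divalent chromium captures as an alkylchromium of trivalent chromium, and this carbon nucleophile adds to the aldehyde in a 6-exo-trig closure that forms the C2–C3 bond (cobalt-catalysed, chromium-mediated alkylation of aldehydes with alkyl iodides, the alkyl variant of the Nozaki–Hiyama–Kishi reaction, used here intramolecularly). The closure passes through a chair in which the C5 methyl and the chromium alkoxide at C3 are both equatorial, because an axial oxygen at C3 would be syn-axial to the axial methyl of C1, so the existing C5 stereocentre controls C3 and the cis (4R,6S) product should result. The step needs chemoselectivity for the aldehyde over the ketone, which alkylchromium reagents show, and the neopentyl carbon offers no beta hydrogen for elimination. The neutral conditions keep the epimerisable C5 centre intact until it has passed its information to C3. Any trans isomer is removed by chromatography here, so that the enantiomeric purity at C3 is not lowered when C5 later becomes sp2.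

Step 7
Reactants: 10 (4R,6S)-4-hydroxy-2,2,6-trimethylcyclohexan-1-one
Product: 11 (1R,5S)-3,3,5-trimethyl-4-oxocyclohexyl 2,2-dimethylpropanoate
Conditions: PivCl, pyridine, DMAP (cat.), CH2Cl2, 0 °C to rt
Reagents that add atoms: pivaloyl chloride, CC(C)(C)C(Cl)=O
Why: DMAP-catalysed acylation of the secondary alcohol gives a pivalate that tolerates LDA, palladium coupling and titanium alkoxide and is later removed in the DIBAL step that also reduces the ester.

Step 8
Reactants: 11 (1R,5S)-3,3,5-trimethyl-4-oxocyclohexyl 2,2-dimethylpropanoate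
Product: 12 (1R)-3,5,5-trimethyl-4-{[(trifluoromethyl)sulfonyl]oxy}cyclohex-3-en-1-yl 2,2-dimethylpropanoate
Conditions: LDA, THF, −78 to 0 °C; then PhNTf2, 0 °C to rt
Reagents that add atoms: N-phenylbis(trifluoromethanesulfonimide), O=S(=O)(N(c1ccccc1)S(=O)(=O)C(F)(F)F)C(F)(F)F
Why: LDA can deprotonate only at C5 because C1 is quaternary, and O-triflation of the enolate gives the tetrasubstituted enol triflate (enolate triflation), which erases the relay stereocentre C5 after it has set C3.

Step 9
Reactants: 12 (1R)-3,5,5-trimethyl-4-{[(trifluoromethyl)sulfonyl]oxy}cyclohex-3-en-1-yl 2,2-dimethylpropanoate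
Product: 13 (1R)-4-(hydroxymethyl)-3,5,5-trimethylcyclohex-3-en-1-yl 2,2-dimethylpropanoate
Conditions: Bu3SnCH2OH, Pd(PPh3)4 (10 mol%), LiCl, 1,4-dioxane, 100 °C
Reagents that add atoms: (tributylstannyl)methanol, CCCC[Sn](CCCC)(CCCC)CO
Why: Migita–Kosugi–Stille coupling of the enol triflate transfers the hydroxymethyl group to C6, with LiCl assisting transmetalation at the triflate.

Step 10
Reactants: 13 (1R)-4-(hydroxymethyl)-3,5,5-trimethylcyclohex-3-en-1-yl 2,2-dimethylpropanoate
Product: 14 (1R,3S,6R)-6-(hydroxymethyl)-1,5,5-trimethyl-7-oxabicyclo[4.1.0]heptan-3-yl 2,2-dimethylpropanoate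
Conditions: Ti(Oi-Pr)4, D-(−)-diethyl tartrate, t-BuOOH, 4 Å MS, CH2Cl2, −20 °C
Reagents that add atoms: tert-butyl hydroperoxide, CC(C)(C)OO
Why: Sharpless asymmetric epoxidation of the allylic alcohol: the titanium complex of D-(−)-diethyl tartrate delivers oxygen to the face of C5=C6 opposite to the C3 ester (reagent control, the same facial rule that gives (2R,3R)-epoxy alcohols from (E)-allylic alcohols), which sets C5 as R together with C6.

Step 11
Reactants: 14 (1R,3S,6R)-6-(hydroxymethyl)-1,5,5-trimethyl-7-oxabicyclo[4.1.0]heptan-3-yl 2,2-dimethylpropanoate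
Product: 15 (1R,3S,6S)-6-formyl-1,5,5-trimethyl-7-oxabicyclo[4.1.0]heptan-3-yl 2,2-dimethylpropanoate
Conditions: Dess–Martin periodinane, NaHCO3, CH2Cl2, 0 °C to rt
Reagents that add atoms: none
Why: Buffered Dess–Martin oxidation converts the primary epoxy alcohol into the aldehyde, which has no alpha hydrogen, so the epoxide stereocentres cannot epimerise.

Step 12
Reactants: 15 (1R,3S,6S)-6-formyl-1,5,5-trimethyl-7-oxabicyclo[4.1.0]heptan-3-yl 2,2-dimethylpropanoate; 16 ethyl (2E)-4-(diethoxyphosphoryl)-3-methylbut-2-enoate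
Product: 17 ethyl (2E,4E)-5-[(1S,4S,6R)-4-[(2,2-dimethylpropanoyl)oxy]-2,2,6-trimethyl-7-oxabicyclo[4.1.0]heptan-1-yl]-3-methylpenta-2,4-dienoate
Conditions: 16, LiHMDS, THF, −78 °C; then 15, −78 to 0 °C
Reagents that add atoms: none
Why: Horner–Wadsworth–Emmons olefination with the lithiated C5 phosphonate forms C7=C8 with E geometry (stabilised phosphonate, hindered aldehyde), the 9E geometry of the reagent is largely kept, and minor 9Z material is removed by chromatography.

Step 13
Reactants: 17 ethyl (2E,4E)-5-[(1S,4S,6R)-4-[(2,2-dimethylpropanoyl)oxy]-2,2,6-trimethyl-7-oxabicyclo[4.1.0]heptan-1-yl]-3-methylpenta-2,4-dienoate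
Product: 18 ethyl (2E)-3-[(2R,6S,7aR)-6-[(2,2-dimethylpropanoyl)oxy]-4,4,7a-trimethyl-2,4,5,6,7,7a-hexahydro-1-benzofuran-2-yl]but-2-enoate
Conditions: Cu(hfacac)2 [copper bis(hexafluoroacetylacetonate), Cu(C5HF6O2)2, 5 mol%], toluene, 110 °C
Reagents that add atoms: none
Why: Copper-catalysed ring expansion of a vinyl oxirane to a 2,5-dihydrofuran: the C6–O bond breaks and the same oxygen, held on its face by C5, closes onto C8 of the s-cis E-alkene, so C5 keeps its configuration and the E geometry translates into 8R (side chain trans to the C5 methyl), while the electron-poor dienoate disfavours a free allyl cation that could scramble the geometry.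

Step 14
Reactants: 18 ethyl (2E)-3-[(2R,6S,7aR)-6-[(2,2-dimethylpropanoyl)oxy]-4,4,7a-trimethyl-2,4,5,6,7,7a-hexahydro-1-benzofuran-2-yl]but-2-enoate
Product: 19 (2R,6S,7aR)-2-[(2E)-4-hydroxybut-2-en-2-yl]-4,4,7a-trimethyl-2,4,5,6,7,7a-hexahydro-1-benzofuran-6-ol
Conditions: DIBAL-H (6 equiv), CH2Cl2, −78 to 0 °C; aq. potassium sodium tartrate
Reagents that add atoms: none
Why: DIBAL reduces the conjugated ester to the allylic alcohol (1,2-reduction) and cleaves the pivalate in the same operation, and the low temperature and neutral work-up protect the acid-labile doubly allylic ether at C8.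

Step 15
Reactants: 19 (2R,6S,7aR)-2-[(2E)-4-hydroxybut-2-en-2-yl]-4,4,7a-trimethyl-2,4,5,6,7,7a-hexahydro-1-benzofuran-6-ol
Product: 20 (2E)-3-[(2R,6S,7aR)-6-hydroxy-4,4,7a-trimethyl-2,4,5,6,7,7a-hexahydro-1-benzofuran-2-yl]but-2-enal
Conditions: MnO2 (activated), CH2Cl2, rt
Reagents that add atoms: none
Why: Activated MnO2 oxidises only the allylic primary alcohol under neutral conditions and leaves the saturated secondary C3 hydroxyl untouched (chemoselective allylic oxidation).

Step 16
Reactants: 21 (2E,4E,6E)-2,7-dimethylocta-2,4,6-trienedial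
Product: 22 (2E,4E,6E)-2,7-dimethylocta-2,4,6-triene-1,8-diol
Conditions: NaBH4, MeOH/CH2Cl2, 0 °C
Reagents that add atoms: none
Why: Borohydride 1,2-reduction of both conjugated aldehydes gives the all-E diol.

Step 17
Reactants: 22 (2E,4E,6E)-2,7-dimethylocta-2,4,6-triene-1,8-diol
Product: 23 [(2E,4E,6E)-8-hydroxy-2,7-dimethylocta-2,4,6-trien-1-yl]triphenylphosphonium bromide
Conditions: PPh3·HBr (0.9 equiv), MeOH, rt
Reagents that add atoms: triphenylphosphine hydrobromide, [Br-].c1ccc(cc1)[PH+](c1ccccc1)c1ccccc1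
Why: Allylic alcohols react with triphenylphosphine hydrobromide through the allyl cation to give the terminal phosphonium salt (standard phosphonium salt formation in polyene synthesis), a deficit of reagent favours the mono salt, and unreacted diol is recovered.

Step 18
Reactants: 20 (2E)-3-[(2R,6S,7aR)-6-hydroxy-4,4,7a-trimethyl-2,4,5,6,7,7a-hexahydro-1-benzofuran-2-yl]but-2-enal; 23 [(2E,4E,6E)-8-hydroxy-2,7-dimethylocta-2,4,6-trien-1-yl]triphenylphosphonium bromide
Product: 24 (2E,4E,6E,8E,10E)-11-[(2R,6S,7aR)-6-hydroxy-4,4,7a-trimethyl-2,4,5,6,7,7a-hexahydro-1-benzofuran-2-yl]-2,7-dimethyldodeca-2,4,6,8,10-pentaen-1-ol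
Conditions: 1,2-epoxybutane, EtOH, reflux, dark; then crystallisation
Reagents that add atoms: none
Why: Wittig reaction with the ylide generated under neutral conditions by the epoxide method (1,2-epoxybutane scavenges HBr) forms C11=C12, the hindered 11Z isomer formed beside the E isomer isomerises on heating to the all-E polyene, and the free hydroxyls and the acid-labile C8 ether tolerate these conditions.

Compound list
1 | isobutyronitrile | CC(C)C#N | starting material
2 | 3-iodo-2,2-dimethylpropanenitrile | N#CC(C)(C)CI | intermediate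
3 | 3-iodo-2,2-dimethylpropan-1-imine (N-aluminated in the flask) | N=CC(C)(C)CI | intermediate
4 | 3-iodo-2,2-dimethylpropanal | O=CC(C)(C)CI | intermediate
5 | (3S,4S)-1-iodo-2,2,4-trimethylhex-5-en-3-yl diisopinocampheylborinate [Ipc from (+)-α-pinene] | C=C[C@H](C)[C@H](OB([C@@H]1C[C@@H]2C[C@H]([C@H]1C)C2(C)C)[C@@H]1C[C@@H]2C[C@H]([C@H]1C)C2(C)C)C(C)(C)CI | intermediate
6 | (3S,4S)-1-iodo-2,2,4-trimethylhex-5-en-3-ol | C=C[C@H](C)[C@H](O)C(C)(C)CI | intermediate
7 | 9-[(3S,4S)-4-hydroxy-6-iodo-3,5,5-trimethylhexyl]-9-borabicyclo[3.3.1]nonane (hydroxyl carried as its borinate in the flask) | C1CCC2CCCC1B2CC[C@H](C)[C@H](O)C(C)(C)CI | intermediate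
8 | (3S,4S)-6-iodo-3,5,5-trimethylhexane-1,4-diol | OCC[C@H](C)[C@H](O)C(C)(C)CI | intermediate
9 | (3S)-6-iodo-3,5,5-trimethyl-4-oxohexanal | O=CC[C@H](C)C(=O)C(C)(C)CI | intermediate
10 | (4R,6S)-4-hydroxy-2,2,6-trimethylcyclohexan-1-one | CC1(C)C[C@H](O)C[C@H](C)C1=O | intermediate
11 | (1R,5S)-3,3,5-trimethyl-4-oxocyclohexyl 2,2-dimethylpropanoate | CC1(C)C[C@H](OC(=O)C(C)(C)C)C[C@H](C)C1=O | intermediate
12 | (1R)-3,5,5-trimethyl-4-{[(trifluoromethyl)sulfonyl]oxy}cyclohex-3-en-1-yl 2,2-dimethylpropanoate | CC1=C(OS(=O)(=O)C(F)(F)F)C(C)(C)C[C@H](OC(=O)C(C)(C)C)C1 | intermediate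
13 | (1R)-4-(hydroxymethyl)-3,5,5-trimethylcyclohex-3-en-1-yl 2,2-dimethylpropanoate | CC1=C(CO)C(C)(C)C[C@H](OC(=O)C(C)(C)C)C1 | intermediate
14 | (1R,3S,6R)-6-(hydroxymethyl)-1,5,5-trimethyl-7-oxabicyclo[4.1.0]heptan-3-yl 2,2-dimethylpropanoate (epoxide anti to the ester) | CC1(C)C[C@H](OC(=O)C(C)(C)C)C[C@@]2(C)O[C@@]12CO | intermediate
15 | (1R,3S,6S)-6-formyl-1,5,5-trimethyl-7-oxabicyclo[4.1.0]heptan-3-yl 2,2-dimethylpropanoate | CC1(C)C[C@H](OC(=O)C(C)(C)C)C[C@@]2(C)O[C@@]12C=O | intermediate
16 | ethyl (2E)-4-(diethoxyphosphoryl)-3-methylbut-2-enoate | CCOC(=O)/C=C(\C)CP(=O)(OCC)OCC | starting material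
17 | ethyl (2E,4E)-5-[(1S,4S,6R)-4-[(2,2-dimethylpropanoyl)oxy]-2,2,6-trimethyl-7-oxabicyclo[4.1.0]heptan-1-yl]-3-methylpenta-2,4-dienoate | CC1(C)C[C@H](OC(=O)C(C)(C)C)C[C@@]2(C)O[C@@]12/C=C/C(C)=C/C(=O)OCC | intermediate
18 | ethyl (2E)-3-[(2R,6S,7aR)-6-[(2,2-dimethylpropanoyl)oxy]-4,4,7a-trimethyl-2,4,5,6,7,7a-hexahydro-1-benzofuran-2-yl]but-2-enoate | CCOC(=O)/C=C(\C)[C@H]1C=C2C(C)(C)C[C@H](OC(=O)C(C)(C)C)C[C@@]2(C)O1 | intermediate
19 | (2R,6S,7aR)-2-[(2E)-4-hydroxybut-2-en-2-yl]-4,4,7a-trimethyl-2,4,5,6,7,7a-hexahydro-1-benzofuran-6-ol | C/C(=C\CO)[C@H]1C=C2C(C)(C)C[C@H](O)C[C@@]2(C)O1 | intermediate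
20 | (2E)-3-[(2R,6S,7aR)-6-hydroxy-4,4,7a-trimethyl-2,4,5,6,7,7a-hexahydro-1-benzofuran-2-yl]but-2-enal | C/C(=C\C=O)[C@H]1C=C2C(C)(C)C[C@H](O)C[C@@]2(C)O1 | intermediate
21 | (2E,4E,6E)-2,7-dimethylocta-2,4,6-trienedial | O=C/C(C)=C/C=C/C=C(C)/C=O | starting material
22 | (2E,4E,6E)-2,7-dimethylocta-2,4,6-triene-1,8-diol | OC/C(C)=C/C=C/C=C(C)/CO | intermediate
23 | [(2E,4E,6E)-8-hydroxy-2,7-dimethylocta-2,4,6-trien-1-yl]triphenylphosphonium bromide | OC/C(C)=C/C=C/C=C(C)/C[P+](c1ccccc1)(c1ccccc1)c1ccccc1.[Br-] | intermediate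
24 | (2E,4E,6E,8E,10E)-11-[(2R,6S,7aR)-6-hydroxy-4,4,7a-trimethyl-2,4,5,6,7,7a-hexahydro-1-benzofuran-2-yl]-2,7-dimethyldodeca-2,4,6,8,10-pentaen-1-ol | CC(/C=C/C=C(\C)[C@H]1C=C2C(C)(C)C[C@H](O)C[C@@]2(C)O1)=C\C=C\C=C(/C)CO | target

Total step count: 18. Longest linear sequence: 16 (steps 1–15 and 18).

Steps most likely to fail

1. Step 6. The alkylchromium may form too slowly from the hindered neopentyl iodide, so that the radical is reduced to the C–H compound or C5 epimerises before ring closure, which would erode the diastereoselectivity. The fallback closes the same bond by a samarium Barbier reaction at the alcohol oxidation level, where no ketone competes; it sets out from 6 and returns at 11.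
   - The hydroxyl of 6 would be etherified with 4-methoxybenzyl trichloroacetimidate and catalytic camphorsulfonic acid (basic etherification is avoided because of the 3-iodo alkoxide) to the PMB ether F1.
   - Hydroboration with 9-BBN-H and buffered peroxide oxidation would give the primary alcohol F2, and Dess–Martin oxidation the aldehyde F3.
   - SmI2 with HMPA in THF would reduce the iodide to an organosamarium that adds to the aldehyde through a chair with the C5 methyl and the new alkoxide equatorial, giving the cyclohexanol F4.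
   - Pivaloylation would give the pivalate F5, DDQ would remove the PMB group to the hydroxy pivalate F6, and Dess–Martin oxidation would give 11.

2. Step 13. The alkene geometry may be lost through ionisation to an allyl cation, giving both C8 epimers, or a thermal 1,5-hydrogen shift from the C5 methyl may open the oxirane to a dienol. The fallback sets C8 by axis-to-centre transfer from an allene; it sets out from 15 and returns at 19.
   - The Ohira–Bestmann reagent with K2CO3 in MeOH would convert the aldehyde into the terminal alkynyl epoxide F7.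
   - Sonogashira coupling with (E)-3-iodobut-2-en-1-ol (Pd(PPh3)2Cl2, CuI, i-Pr2NH) would give the enyne epoxide F8.
   - Anti-SN2′ reduction with an N-heterocyclic carbene copper hydride ((IPr)CuCl, NaOt-Bu, polymethylhydrosiloxane, toluene, 0 °C; fluoride work-up) would deliver hydride to C8 anti to the departing oxygen and give the allenol F9 with an (S)-configured axis.
   - AgNO3 in aqueous acetone would close the tertiary hydroxyl onto C8 in a 5-endo cyclisation to the dihydrofuran pivalate F10 (8R), and K2CO3 in MeOH would remove the pivalate to give 19.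

3. Step 9. Transmetalation of the sp3 stannane at the hindered tetrasubstituted enol triflate may be so slow that triflate hydrolysis or reduction outruns the coupling. The fallback sets out from 12 and returns at 13: palladium-catalysed formylation with CO and Bu3SnH (Pd(PPh3)4, THF, 50 °C) would give the enal F11, and Luche reduction (NaBH4, CeCl3·7H2O, MeOH, 0 °C) would give 13 with the pivalate intact.

Further compounds
F1 | step 6 | 1-({[(3S,4S)-1-iodo-2,2,4-trimethylhex-5-en-3-yl]oxy}methyl)-4-methoxybenzene | C=C[C@H](C)[C@H](OCc1ccc(OC)cc1)C(C)(C)CI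
F2 | step 6 | (3S,4S)-6-iodo-4-[(4-methoxyphenyl)methoxy]-3,5,5-trimethylhexan-1-ol | OCC[C@H](C)[C@H](OCc1ccc(OC)cc1)C(C)(C)CI
F3 | step 6 | (3S,4S)-6-iodo-4-[(4-methoxyphenyl)methoxy]-3,5,5-trimethylhexanal | O=CC[C@H](C)[C@H](OCc1ccc(OC)cc1)C(C)(C)CI
F4 | step 6 | (1R,4S,5S)-4-[(4-methoxyphenyl)methoxy]-3,3,5-trimethylcyclohexan-1-ol | CC1(C)C[C@H](O)C[C@H](C)[C@@H]1OCc1ccc(OC)cc1
F5 | step 6 | (1R,4S,5S)-4-[(4-methoxyphenyl)methoxy]-3,3,5-trimethylcyclohexyl 2,2-dimethylpropanoate | CC1(C)C[C@H](OC(=O)C(C)(C)C)C[C@H](C)[C@@H]1OCc1ccc(OC)cc1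
F6 | step 6 | (1R,4S,5S)-4-hydroxy-3,3,5-trimethylcyclohexyl 2,2-dimethylpropanoate | CC1(C)C[C@H](OC(=O)C(C)(C)C)C[C@H](C)[C@@H]1O
F7 | step 13 | (1R,3S,6R)-6-ethynyl-1,5,5-trimethyl-7-oxabicyclo[4.1.0]heptan-3-yl 2,2-dimethylpropanoate | CC1(C)C[C@H](OC(=O)C(C)(C)C)C[C@@]2(C)O[C@@]12C#C
F8 | step 13 | (1R,3S,6R)-6-[(3E)-5-hydroxy-3-methylpent-3-en-1-yn-1-yl]-1,5,5-trimethyl-7-oxabicyclo[4.1.0]heptan-3-yl 2,2-dimethylpropanoate | CC1(C)C[C@H](OC(=O)C(C)(C)C)C[C@@]2(C)O[C@@]12C#C/C(C)=C/CO
F9 | step 13 | (1S,3R)-3-hydroxy-4-[(3E)-5-hydroxy-3-methylpenta-1,3-dien-1-ylidene]-3,5,5-trimethylcyclohexyl 2,2-dimethylpropanoate with (S)-configured allene axis | CC1(C)C[C@H](OC(=O)C(C)(C)C)C[C@@](C)(O)C1=[C@@]=C([H])/C(C)=C/CO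
F10 | step 13 | (2R,6S,7aR)-2-[(2E)-4-hydroxybut-2-en-2-yl]-4,4,7a-trimethyl-2,4,5,6,7,7a-hexahydro-1-benzofuran-6-yl 2,2-dimethylpropanoate | C/C(=C\CO)[C@H]1C=C2C(C)(C)C[C@H](OC(=O)C(C)(C)C)C[C@@]2(C)O1
F11 | step 9 | (1R)-4-formyl-3,5,5-trimethylcyclohex-3-en-1-yl 2,2-dimethylpropanoate | CC1=C(C=O)C(C)(C)C[C@H](OC(=O)C(C)(C)C)C1
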